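**Retrosynthetic overview**
1. Numbering: briarane numbering. Ring A is the cyclohexane C1/C10/C11/C12/C13/C14, ring B the ten-membered carbocycle C1–C10, ring C the γ-lactone O–C7–C8–C17–C19. β is the face of ring A that carries the C15 methyl.
2. Enabling feature: on ring A the array C2(OAc)–C1(quaternary, C15)–C14(OH) is an anti-1,3-diol monoacetate around a quaternary carbon. This is the retron of a semipinacol shift of an α-hydroxy epoxide followed by Evans–Tishchenko reduction, so C1 can be inserted into the C14–C10 bond of a cyclopentanol.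
3. Disconnections: ring C by O9-to-O7 translactonisation of a temporary C9 lactone; ring B at C6–C7 (Nozaki–Hiyama–Kishi); C8–C9 (Nozaki–Hiyama–Kishi) plus dihydroxylation of C8=C7; ring A back to epoxy cyclopentanol 21, made from cyclopentanone 8 and alkenyl iodide 17.
4. Stereochemistry: one carbinol (C14) is set by CBS reduction and all other centres are relayed from it. C10 is carried as the epimer that matches the shift and is inverted at the aldehyde stage (step 15).
5. Order of rings: five-membered carbocycle (bought) → ring A (step 12) → temporary C9 lactone (step 17) → ring B (step 23) → ring C (step 24).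

Key step: step 12

Remark on the chemistry: iodide 29 is used as the racemate, so 30 and 31 are pairs of C17 epimers. They converge to one epimer in step 18.

Step 1
Reactants: 1 3-methylcyclopent-2-en-1-one
Product: 2 (R)-3-methylcyclopent-2-en-1-ol
Conditions: (S)-Me-CBS oxazaborolidine [(S)-1-methyl-3,3-diphenyltetrahydro-1H,3H-pyrrolo[1,2-c][1,3,2]oxazaborole] (10 mol%), BH3·SMe2, THF, −20 °C; MeOH, aqueous work-up
Reagents that add atoms: none
Why: Corey–Bakshi–Shibata reduction, in which the alkene-bearing side of the enone acts as the large group, should deliver hydride to one face and give the (R)-carbinol C14 that starts the stereochemical relay.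

Step 2
Reactants: 2 (R)-3-methylcyclopent-2-en-1-ol
Product: 3 (1R,2R,5S)-5-methyl-6-oxabicyclo[3.1.0]hexan-2-ol (oxirane cis to the hydroxyl)
Conditions: VO(acac)2 (1 mol%), t-BuOOH (decane), CH2Cl2, 0 °C
Reagents that add atoms: tert-butyl hydroperoxide CC(C)(C)OO
Why: Hydroxyl-directed vanadium-catalysed epoxidation places the oxirane on the face of the C14 hydroxyl and so sets C11 (final configuration) and C10.

Step 3
Reactants: 3 (1R,2R,5S)-5-methyl-6-oxabicyclo[3.1.0]hexan-2-ol
Product: 5 (1R,2S,3S)-2-(hydroxymethyl)-3-methylcyclopentane-1,3-diol, via silylmethyl diol 4 (not isolated)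
Conditions: i-PrOMe2SiCH2MgCl (3 equiv), CuI (10 mol%), THF, −30 to 0 °C; then KF, KHCO3, 30% H2O2, THF–MeOH, rt
Reagents that add atoms: (isopropoxydimethylsilyl)methylmagnesium chloride CC(C)O[Si](C)(C)C[Mg]Cl; hydrogen peroxide OO
Why: Copper-catalysed SN2 opening of the 2,3-epoxy alcohol at the secondary carbon C10 (C11 is tertiary) occurs with inversion and puts C9 trans to O11 and O14, and the Tamao oxidation turns C–Si into C–OH without touching a stereocentre.

Step 4
Reactants: 5 (1R,2S,3S)-2-(hydroxymethyl)-3-methylcyclopentane-1,3-diol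
Product: 6 (1R,2S,3S)-3-methyl-2-(triethylsilyloxymethyl)cyclopentane-1,3-diol
Conditions: Et3SiCl (1.0 equiv), imidazole, CH2Cl2, −40 °C
Reagents that add atoms: chlorotriethylsilane CC[Si](Cl)(CC)CC
Why: Selective silylation, because the primary hydroxyl reacts far faster with one equivalent of silyl chloride than the secondary and tertiary ones.

Step 5
Reactants: 6 (1R,2S,3S)-3-methyl-2-(triethylsilyloxymethyl)cyclopentane-1,3-diol
Product: 7 (2R,3S)-3-hydroxy-3-methyl-2-(triethylsilyloxymethyl)cyclopentan-1-one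
Conditions: Dess–Martin periodinane, NaHCO3, CH2Cl2, 0 °C
Reagents that add atoms: none
Why: Dess–Martin oxidation touches only the secondary carbinol, and the buffered non-basic medium should spare the β-hydroxy ketone from dehydration and C10 from epimerisation.

Step 6
Reactants: 7 (2R,3S)-3-hydroxy-3-methyl-2-(triethylsilyloxymethyl)cyclopentan-1-one
Product: 8 (2R,3S)-3-(tert-butyldimethylsilyloxy)-3-methyl-2-(triethylsilyloxymethyl)cyclopentan-1-one
Conditions: t-BuMe2SiOTf, 2,6-lutidine, CH2Cl2, −78 to 0 °C
Reagents that add atoms: tert-butyldimethylsilyl triflate CC(C)(C)[Si](C)(C)OS(=O)(=O)C(F)(F)F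
Why: Silyl triflate with a hindered pyridine base silylates the tertiary alcohol under conditions too mild for β-elimination.

Step 7
Reactants: 9 5-bromopent-2-yne; 10 propyne
Product: 13 (Z)-1-iodo-2-methylhept-1-en-5-yne, via Grignard reagent 11 (not isolated), via alkenylcopper 12 (not isolated)
Conditions: Mg, THF; CuBr·SMe2, Et2O–Me2S, −45 °C; propyne, −25 °C; I2, −50 to 0 °C
Reagents that add atoms: iodine II
Why: Normant carbocupration adds the alkylcopper syn across propyne with copper at the terminal carbon, so chain and copper are cis and iodinolysis with retention gives the Z geometry of the later C5=C6 bond.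

Step 8
Reactants: 13 (Z)-1-iodo-2-methylhept-1-en-5-yne
Product: 15 (Z)-trimethyl(2-methylhept-1-en-5-yn-1-yl)silane, via alkenyllithium 14 (not isolated)
Conditions: t-BuLi (2.1 equiv), Et2O, −78 °C; Me3SiCl, −78 °C to rt
Reagents that add atoms: chlorotrimethylsilane C[Si](C)(C)Cl
Why: Iodine–lithium exchange and silylation both proceed with retention, and the silane masks the future C6 iodide against t-BuLi (step 10) and against the first chromium coupling (step 17).

Step 9
Reactants: 15 (Z)-trimethyl(2-methylhept-1-en-5-yn-1-yl)silane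
Product: 17 (1Z,5E)-6-iodo-2-methyl-1-(trimethylsilyl)hepta-1,5-diene, via alkenylzirconocene chloride 16 (not isolated)
Conditions: Cp2Zr(H)Cl (2 equiv), THF, rt to 40 °C; I2, 0 °C
Reagents that add atoms: iodine II
Why: Schwartz hydrozirconation is a syn addition that, after equilibration with excess reagent, leaves zirconium on the alkyne carbon next to the methyl group, and iodinolysis with retention gives the E iodide while the trisubstituted vinylsilane stays inert.

Step 10
Reactants: 17 (1Z,5E)-6-iodo-2-methyl-1-(trimethylsilyl)hepta-1,5-diene; 8 (2R,3S)-3-(tert-butyldimethylsilyloxy)-3-methyl-2-(triethylsilyloxymethyl)cyclopentan-1-one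
Product: 20 1-alkenylcyclopentanol (alkenyl carbon C1 on the β face of C14, cis to O11; 14-OH α), via alkenyllithium 18 (not isolated), via alkenylcerium dichloride 19 (not isolated)
Conditions: 17, t-BuLi (2 equiv), Et2O, −78 °C; CeCl3, THF, −78 °C; then 8, −78 °C
Reagents that add atoms: none
Why: The weakly basic organocerium reagent adds 1,2 to the enolisable β-silyloxy ketone without elimination, and it should attack the face opposite to the adjacent C9 side chain and the C20 methyl, which sets the C14 carbinol.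

Step 11
Reactants: 20 1-alkenylcyclopentanol
Product: 21 (1R,2S)-epoxy cyclopentanol (α-hydroxy epoxide)
Conditions: VO(acac)2 (5 mol%), t-BuOOH (decane), CH2Cl2, 0 °C
Reagents that add atoms: tert-butyl hydroperoxide CC(C)(C)OO
Why: Hydroxyl-directed vanadium epoxidation touches only the allylic C1=C2 bond; in the vanadate transition state (O–C14–C1=C2 near 50°) the unbranched C13 methylene takes the place next to the C15 methyl (A(1,2) strain) and the branched C10 points away from the reagent, which should expose the face that gives the (1R,2S)-oxirane.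

Step 12
Reactants: 21 (1R,2S)-epoxy cyclopentanol
Product: 24 ring A monoacetate (2-OAc, 14α-OH, 11β-OTBS, 10α-CH2OTES), via samarium-bound hydroxy ketone 22 (not isolated), via acetaldehyde hemiacetal 23 (not isolated)
Conditions: SmI2 (30 mol%), CH3CHO (10 equiv), THF–ClCH2CH2Cl, −10 °C to rt
Reagents that add atoms: acetaldehyde CC=O
Why: Trivalent samarium formed in situ binds O14 and the oxirane oxygen, the C1–O bond opens at its tertiary end and the antiperiplanar C14–C10 bond shifts to C1 (semipinacol rearrangement of an α-hydroxy epoxide), so C1 is inserted into the five-membered ring and ring A arises by a 1,2-shift and not by a chain-end closure. C1 is set by inversion at the oxirane carbon, C10 migrates with retention and C2 keeps the oxirane configuration. The freed C2 alkoxide adds to acetaldehyde and the samarium-bound hemiacetal 23 passes hydride to C14=O through the chair-like Evans–Tishchenko transition state, which gives the 2,14-anti relationship (axial 14α-OH) and leaves the acetate on O2 only. The closest known reaction type is the SmI2-promoted tandem semipinacol rearrangement/Tishchenko reduction of α-hydroxy epoxides to 2-quaternary 1,3-diol monoesters, ring-enlarging cases included. The step needs C10 and not C13 to migrate: C10 is the tertiary carbon, and in the rotamer with C14–C10 anti to C1–O the small C15 methyl lies over the ring and the C2 chain points outward towards a chair with axial C15, whereas the C13 rotamer forces the C2 chain over the ring. The bulky non-chelating silyl ethers keep samarium on O14 and the oxirane oxygen.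

Step 13
Reactants: 24 ring A monoacetate
Product: 25 14-O-tert-butyldimethylsilyl ether of 24
Conditions: t-BuMe2SiOTf, 2,6-lutidine, CH2Cl2, 0 °C
Reagents that add atoms: tert-butyldimethylsilyl triflate CC(C)(C)[Si](C)(C)OS(=O)(=O)C(F)(F)F
Why: The reactive silyl triflate should silylate even the hindered axial C14 hydroxyl, which blocks O2-to-O14 acetyl migration and oxidation at C14.

Step 14
Reactants: 25 14-O-tert-butyldimethylsilyl ether of 24
Product: 26 10-epi C9 aldehyde (formyl group α, axial)
Conditions: (COCl)2, DMSO, CH2Cl2, −78 to −40 °C; Et3N, −78 to 0 °C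
Reagents that add atoms: none
Why: Swern conditions convert primary triethylsilyl ethers directly into aldehydes, while the secondary and tertiary tert-butyldimethylsilyl ethers, the acetate and the vinylsilane are left alone.

Step 15
Reactants: 26 10-epi C9 aldehyde
Product: 27 C9 aldehyde with natural C10 (formyl group β, equatorial; H10 α)
Conditions: 1,8-diazabicyclo[5.4.0]undec-7-ene (DBU, 0.3 equiv), toluene, rt
Reagents that add atoms: none
Why: Base-mediated epimerisation through the enolate is driven by loss of the syn-axial contact between the formyl group and the C14 silyl ether, and reprotonation from the open α face (the β face is screened by axial C15 and O11) leads to the same natural C10 configuration.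

Step 16
Reactants: 28 ethyl 2-methylbuta-2,3-dienoate
Product: 29 ethyl 3-iodo-2-methylbut-3-enoate (racemic)
Conditions: NaI, AcOH, 40 °C
Reagents that add atoms: sodium iodide [Na+].[I-]
Why: Hydroiodination of a 2,3-allenoate: iodide adds to the central allene carbon and the dienolate is protonated at the α-carbon, which gives the β-iodo-β,γ-unsaturated ester.

Step 17
Reactants: 27 C9 aldehyde with natural C10; 29 ethyl 3-iodo-2-methylbut-3-enoate
Product: 31 temporary C9 lactone (β-methylene-γ-lactone, 9S, C17 epimers), via hydroxy ester 30 (not isolated)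
Conditions: CrCl2 (6 equiv), NiCl2 (2 mol%), DMSO, rt; then pyridinium p-toluenesulfonate, benzene, 50 °C
Reagents that add atoms: none
Why: The Nozaki–Hiyama–Kishi coupling tolerates acetate, silyl ethers and vinylsilane; the formyl hydrogen has to sit in the cleft between axial C15 and the axial O11 silyl ether, so the alkenylchromium reagent should reach C9 past the small equatorial C20 methyl and not past the C2 side chain, which gives (9S), and the γ-hydroxy ester then lactonises under mild acid.

Step 18
Reactants: 31 temporary C9 lactone (C17 epimers)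
Product: 33 (17R)-C9 lactone (C18 methyl cis to ring A on the lactone), via lithium dienolate 32 (not isolated)
Conditions: LiN(SiMe3)2 (1.05 equiv), THF, −78 °C; AcOH, −78 °C
Reagents that add atoms: none
Why: Only the doubly activated C17–H is removed, and kinetic α-protonation of the extended enolate (deconjugative protonation) from the face opposite to the large ring A substituent on C9 should merge both epimers into (17R).

Step 19
Reactants: 33 (17R)-C9 lactone
Product: 34 (Z)-vinyl iodide lactone
Conditions: N-iodosuccinimide, (CF3)2CHOH, 0 °C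
Reagents that add atoms: N-iodosuccinimide O=C1CCC(=O)N1I
Why: Iododesilylation is an ipso substitution that keeps the Z geometry, and the electron-rich vinylsilane should react well before the hindered, inductively deactivated exocyclic methylene.

Step 20
Reactants: 34 (Z)-vinyl iodide lactone
Product: 35 (8S)-8-hydroxy-8-(hydroxymethyl) lactone diol
Conditions: OsO4 (5 mol%), N-methylmorpholine N-oxide, acetone–H2O, rt
Reagents that add atoms: N-methylmorpholine N-oxide C[N+]1([O-])CCOCC1; water O
Why: Upjohn dihydroxylation should strike the exocyclic C8=C7 bond on the lactone face opposite to ring A (on C9) and to the C18 methyl (on C17), which sets C8 with O8 trans to C10, while the vinyl iodide is deactivated towards OsO4.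

Step 21
Reactants: 35 lactone diol
Product: 36 7,8-bis(triethylsilyl) ether
Conditions: Et3SiOTf (3 equiv), 2,6-lutidine, CH2Cl2, −78 to 0 °C
Reagents that add atoms: triethylsilyl triflate CC[Si](CC)(CC)OS(=O)(=O)C(F)(F)F
Why: The silyl triflate caps the primary and the tertiary hydroxyl at once, which stops migration of the lactone to O7 and makes O8 non-chelating for step 23.

Step 22
Reactants: 36 7,8-bis(triethylsilyl) ether
Product: 37 C7 aldehyde (8-OTES)
Conditions: (COCl)2, DMSO, CH2Cl2, −78 to −40 °C; Et3N, −78 to 0 °C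
Reagents that add atoms: none
Why: The Swern reagent again cleaves and oxidises only the primary triethylsilyl ether, and the resulting α-silyloxy aldehyde has no α-hydrogen and cannot epimerise.

Step 23
Reactants: 37 C7 aldehyde (8-OTES)
Product: 38 ring B allylic alcohol (7S, C9 lactone still in place)
Conditions: CrCl2 (15 equiv), NiCl2 (5 mol%), DMSO–THF, 0.002 M, rt
Reagents that add atoms: none
Why: The intramolecular Nozaki–Hiyama–Kishi reaction at high dilution closes ring B at C6–C7 with retention of the Z geometry; the cis-fused C9 lactone holds C7 and C10 on one face as a turn element, and attack anti to the C8–O bond (polar Felkin–Anh, non-chelating silyl ether, smaller C17 branch next to the incoming carbon) should give (7S).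

Step 24
Reactants: 38 ring B allylic alcohol
Product: 40 tris-silylated derivative of the target (C7 lactone, 9-OAc), via C7 lactone 9-alcohol 39 (not isolated)
Conditions: DBU (0.2 equiv), toluene, 40 °C; then Ac2O, Et3N, 4-(dimethylamino)pyridine, rt
Reagents that add atoms: acetic anhydride CC(=O)OC(C)=O
Why: Base-catalysed translactonisation through the bicyclic tetrahedral intermediate moves the acyl group from O9 to O7, driven by release of the cisoid C7–C8–C9–C10 arrangement that the C9 lactone imposes on ring B (natural 9-hydroxy briaranes are C7 lactones), and the freed C9 hydroxyl is then acetylated under nucleophilic catalysis.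

Step 25
Reactants: 40 tris-silylated derivative of the target
Product: 41 target
Conditions: HF·pyridine, pyridine, THF, 0 °C to rt
Reagents that add atoms: none
Why: Acidic fluoride removes both tert-butyldimethylsilyl ethers and the triethylsilyl ether without the basic conditions that would trigger acetyl migration (O2 to O14, O9 to O8 or O11) or lactone opening.

**Compound list**
1 | 3-methylcyclopent-2-en-1-one | CC1=CC(=O)CC1 | starting material
2 | (R)-3-methylcyclopent-2-en-1-ol | O[C@H]1C=C(C)CC1 | intermediate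
3 | (1R,2R,5S)-5-methyl-6-oxabicyclo[3.1.0]hexan-2-ol | O[C@H]1[C@H]2O[C@@]2(C)CC1 | intermediate
4 | (1R,2S,3S)-2-[(isopropoxydimethylsilyl)methyl]-3-methylcyclopentane-1,3-diol | O[C@H]1[C@H](C[Si](C)(C)OC(C)C)[C@@](C)(O)CC1 | intermediate
5 | (1R,2S,3S)-2-(hydroxymethyl)-3-methylcyclopentane-1,3-diol | O[C@H]1[C@H](CO)[C@@](C)(O)CC1 | intermediate
6 | (1R,2S,3S)-3-methyl-2-(triethylsilyloxymethyl)cyclopentane-1,3-diol | O[C@H]1[C@H](CO[Si](CC)(CC)CC)[C@@](C)(O)CC1 | intermediate
7 | (2R,3S)-3-hydroxy-3-methyl-2-(triethylsilyloxymethyl)cyclopentan-1-one | O=C1[C@H](CO[Si](CC)(CC)CC)[C@@](C)(O)CC1 | intermediate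
8 | (2R,3S)-3-(tert-butyldimethylsilyloxy)-3-methyl-2-(triethylsilyloxymethyl)cyclopentan-1-one | O=C1[C@H](CO[Si](CC)(CC)CC)[C@@](C)(O[Si](C)(C)C(C)(C)C)CC1 | intermediate
9 | 5-bromopent-2-yne | CC#CCCBr | starting material
10 | propyne | CC#C | starting material
11 | pent-3-yn-1-ylmagnesium bromide | CC#CCC[Mg]Br | intermediate
12 | (Z)-(2-methylhept-1-en-5-yn-1-yl)copper | [Cu]/C=C(/C)CCC#CC | intermediate
13 | (Z)-1-iodo-2-methylhept-1-en-5-yne | I/C=C(/C)CCC#CC | intermediate
14 | (Z)-(2-methylhept-1-en-5-yn-1-yl)lithium | [Li]/C=C(/C)CCC#CC | intermediate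
15 | (Z)-trimethyl(2-methylhept-1-en-5-yn-1-yl)silane | C[Si](C)(C)/C=C(/C)CCC#CC | intermediate
16 | alkenylzirconocene chloride from 15 (Zr on C1, E) | C[Si](C)(C)/C=C(/C)CC/C=C(C)/[Zr](Cl)(C1C=CC=C1)C1C=CC=C1 | intermediate
17 | (1Z,5E)-6-iodo-2-methyl-1-(trimethylsilyl)hepta-1,5-diene | C[Si](C)(C)/C=C(/C)CC/C=C(C)/I | intermediate
18 | alkenyllithium from 17 | C[Si](C)(C)/C=C(/C)CC/C=C(C)/[Li] | intermediate
19 | alkenylcerium dichloride from 18 | C[Si](C)(C)/C=C(/C)CC/C=C(C)/[Ce](Cl)Cl | intermediate
20 | 1-alkenylcyclopentanol (C1 β on C14, 14-OH α, C9 chain α, O11 β) | C[Si](C)(C)/C=C(/C)CC/C=C(C)/[C@]1(O)CC[C@](C)(O[Si](C)(C)C(C)(C)C)[C@H]1CO[Si](CC)(CC)CC | intermediate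
21 | (1R,2S)-epoxy cyclopentanol | C[Si](C)(C)/C=C(/C)CC[C@@H]1O[C@@]1(C)[C@]2(O)CC[C@](C)(O[Si](C)(C)C(C)(C)C)[C@H]2CO[Si](CC)(CC)CC | intermediate
22 | ring-enlarged 2-hydroxy 14-ketone (drawn as the free alcohol) | C[Si](C)(C)/C=C(/C)CC[C@H](O)[C@@]1(C)C(=O)CC[C@](C)(O[Si](C)(C)C(C)(C)C)[C@H]1CO[Si](CC)(CC)CC | intermediate
23 | acetaldehyde hemiacetal of 22 (hemiacetal carbon undefined) | C[Si](C)(C)/C=C(/C)CC[C@H](OC(C)O)[C@@]1(C)C(=O)CC[C@](C)(O[Si](C)(C)C(C)(C)C)[C@H]1CO[Si](CC)(CC)CC | intermediate
24 | ring A monoacetate (2-OAc, 14α-OH, 11β-OTBS, 10α-CH2OTES) | C[Si](C)(C)/C=C(/C)CC[C@H](OC(C)=O)[C@@]1(C)[C@@H](O)CC[C@](C)(O[Si](C)(C)C(C)(C)C)[C@H]1CO[Si](CC)(CC)CC | intermediate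
25 | 14-O-TBS ether of 24 | C[Si](C)(C)/C=C(/C)CC[C@H](OC(C)=O)[C@@]1(C)[C@@H](O[Si](C)(C)C(C)(C)C)CC[C@](C)(O[Si](C)(C)C(C)(C)C)[C@H]1CO[Si](CC)(CC)CC | intermediate
26 | 10-epi C9 aldehyde | C[Si](C)(C)/C=C(/C)CC[C@H](OC(C)=O)[C@@]1(C)[C@@H](O[Si](C)(C)C(C)(C)C)CC[C@](C)(O[Si](C)(C)C(C)(C)C)[C@H]1C=O | intermediate
27 | C9 aldehyde, natural C10 | C[Si](C)(C)/C=C(/C)CC[C@H](OC(C)=O)[C@@]1(C)[C@@H](O[Si](C)(C)C(C)(C)C)CC[C@](C)(O[Si](C)(C)C(C)(C)C)[C@@H]1C=O | intermediate
28 | ethyl 2-methylbuta-2,3-dienoate | C=C=C(C)C(=O)OCC | starting material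
29 | ethyl 3-iodo-2-methylbut-3-enoate (racemic) | C=C(I)C(C)C(=O)OCC | intermediate
30 | (9S)-hydroxy ester (C17 epimers) | C[Si](C)(C)/C=C(/C)CC[C@H](OC(C)=O)[C@@]1(C)[C@@H](O[Si](C)(C)C(C)(C)C)CC[C@](C)(O[Si](C)(C)C(C)(C)C)[C@@H]1[C@H](O)C(=C)C(C)C(=O)OCC | intermediate
31 | temporary C9 lactone (C17 epimers) | C[Si](C)(C)/C=C(/C)CC[C@H](OC(C)=O)[C@@]1(C)[C@@H](O[Si](C)(C)C(C)(C)C)CC[C@](C)(O[Si](C)(C)C(C)(C)C)[C@@H]1[C@@H]2OC(=O)C(C)C2=C | intermediate
32 | lithium dienolate of 31 | C[Si](C)(C)/C=C(/C)CC[C@H](OC(C)=O)[C@@]1(C)[C@@H](O[Si](C)(C)C(C)(C)C)CC[C@](C)(O[Si](C)(C)C(C)(C)C)[C@@H]1[C@@H]2OC(O[Li])=C(C)C2=C | intermediate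
33 | (17R)-C9 lactone | C[Si](C)(C)/C=C(/C)CC[C@H](OC(C)=O)[C@@]1(C)[C@@H](O[Si](C)(C)C(C)(C)C)CC[C@](C)(O[Si](C)(C)C(C)(C)C)[C@@H]1[C@@H]2OC(=O)[C@H](C)C2=C | intermediate
34 | (Z)-vinyl iodide lactone | I/C=C(/C)CC[C@H](OC(C)=O)[C@@]1(C)[C@@H](O[Si](C)(C)C(C)(C)C)CC[C@](C)(O[Si](C)(C)C(C)(C)C)[C@@H]1[C@@H]2OC(=O)[C@H](C)C2=C | intermediate
35 | (8S)-lactone diol | I/C=C(/C)CC[C@H](OC(C)=O)[C@@]1(C)[C@@H](O[Si](C)(C)C(C)(C)C)CC[C@](C)(O[Si](C)(C)C(C)(C)C)[C@@H]1[C@@H]2OC(=O)[C@H](C)[C@]2(O)CO | intermediate
36 | 7,8-bis(triethylsilyl) ether | I/C=C(/C)CC[C@H](OC(C)=O)[C@@]1(C)[C@@H](O[Si](C)(C)C(C)(C)C)CC[C@](C)(O[Si](C)(C)C(C)(C)C)[C@@H]1[C@@H]2OC(=O)[C@H](C)[C@]2(O[Si](CC)(CC)CC)CO[Si](CC)(CC)CC | intermediate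
37 | C7 aldehyde (8-OTES) | I/C=C(/C)CC[C@H](OC(C)=O)[C@@]1(C)[C@@H](O[Si](C)(C)C(C)(C)C)CC[C@](C)(O[Si](C)(C)C(C)(C)C)[C@@H]1[C@@H]2OC(=O)[C@H](C)[C@]2(O[Si](CC)(CC)CC)C=O | intermediate
38 | ring B allylic alcohol (7S, C9 lactone) | CC(=O)O[C@H]1CC/C(C)=C\[C@H](O)[C@@]2(O[Si](CC)(CC)CC)[C@@H](C)C(=O)O[C@H]2[C@@H]3[C@]1(C)[C@@H](O[Si](C)(C)C(C)(C)C)CC[C@]3(C)O[Si](C)(C)C(C)(C)C | intermediate
39 | C7 lactone 9-alcohol | CC(=O)O[C@H]1CC/C(C)=C\[C@@H]2OC(=O)[C@H](C)[C@@]2(O[Si](CC)(CC)CC)[C@@H](O)[C@@H]2[C@]1(C)[C@@H](O[Si](C)(C)C(C)(C)C)CC[C@]2(C)O[Si](C)(C)C(C)(C)C | intermediate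
40 | 8-O-TES-11,14-di-O-TBS derivative of the target | CC(=O)O[C@H]1CC/C(C)=C\[C@@H]2OC(=O)[C@H](C)[C@@]2(O[Si](CC)(CC)CC)[C@@H](OC(C)=O)[C@@H]2[C@]1(C)[C@@H](O[Si](C)(C)C(C)(C)C)CC[C@]2(C)O[Si](C)(C)C(C)(C)C | intermediate
41 | target | CC(=O)O[C@H]1CC/C(C)=C\[C@@H]2OC(=O)[C@H](C)[C@@]2(O)[C@@H](OC(C)=O)[C@@H]2[C@]1(C)[C@@H](O)CC[C@]2(C)O | target

**Step count and risks**

Total step count: 25. Longest linear sequence: 21 steps (steps 1–6, 10–15 and 17–25).

The three steps most likely to fail are steps 12, 23 and 15.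

**Step 12.** The shift may be accompanied by migration of C13. The hydride transfer may also lag, because the new axial C14–O bond becomes syn-axial to the C9 side chain, so that retro-aldol cleavage or acetal formation of the ketone can take over.
The fallback separates the two events and puts them under different control.
- It sets out from 21.
- Silylation (Me3SiCl, imidazole) gives the O14 trimethylsilyl ether of the epoxy cyclopentanol F1.
- TiCl4-promoted rearrangement of F1 at −78 °C (Suzuki–Tsuchihashi type, strictly antiperiplanar) gives hydroxy ketone 22 after aqueous work-up.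
- Hydroxyl-directed reduction with Me4NBH(OAc)3 (Evans–Saksena, anti-selective) gives the 2,14-anti diol F2.
- Acetylation of the less hindered C2 hydroxyl (Ac2O, pyridine, 0 °C) comes back to the route at 24.

**Step 23.** Oligomerisation can compete with closure of the ten-membered ring. The constraint of the forming ring may also override the Felkin–Anh preference, which would mean poor facial selectivity at C7.
The fallback corrects C7 after closure instead of during it.
- It sets out from 37.
- The closure mixture contains the 7-epimeric ring B alcohol F3.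
- Dess–Martin oxidation converts the mixture to the ring B enone F4.
- 1,2-Reduction of F4 (NaBH4, CeCl3, MeOH, −78 °C, Luche) from the outer face of the ring comes back to the route at 38.

**Step 15.** The enolate may expel the axial C11 silyloxy group (β-elimination to the C10=C11 enal) faster than it is reprotonated.
The fallback replaces equilibration by soft enolisation and kinetic protonation.
- It sets out from 26.
- Me3SiOTf and Et3N (CH2Cl2, −78 °C) give the exocyclic C10=C9 trimethylsilyl enol ether F5 without a free enolate.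
- Hydrolysis of F5 with aqueous citric acid in THF at 0 °C protonates C10 from the open α face and comes back to the route at 27.

**Further compounds**
F1 | step 12 | O14 trimethylsilyl ether of the epoxy cyclopentanol | C[Si](C)(C)/C=C(/C)CC[C@@H]1O[C@@]1(C)[C@]2(O[Si](C)(C)C)CC[C@](C)(O[Si](C)(C)C(C)(C)C)[C@H]2CO[Si](CC)(CC)CC
F2 | step 12 | 2,14-anti diol | C[Si](C)(C)/C=C(/C)CC[C@H](O)[C@@]1(C)[C@@H](O)CC[C@](C)(O[Si](C)(C)C(C)(C)C)[C@H]1CO[Si](CC)(CC)CC
F3 | step 23 | 7-epimeric ring B alcohol | CC(=O)O[C@H]1CC/C(C)=C\[C@@H](O)[C@@]2(O[Si](CC)(CC)CC)[C@@H](C)C(=O)O[C@H]2[C@@H]3[C@]1(C)[C@@H](O[Si](C)(C)C(C)(C)C)CC[C@]3(C)O[Si](C)(C)C(C)(C)C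
F4 | step 23 | ring B enone | CC(=O)O[C@H]1CC/C(C)=C\C(=O)[C@@]2(O[Si](CC)(CC)CC)[C@@H](C)C(=O)O[C@H]2[C@@H]3[C@]1(C)[C@@H](O[Si](C)(C)C(C)(C)C)CC[C@]3(C)O[Si](C)(C)C(C)(C)C
F5 | step 15 | exocyclic C10=C9 trimethylsilyl enol ether | C[Si](C)(C)/C=C(/C)CC[C@H](OC(C)=O)[C@@]1(C)[C@@H](O[Si](C)(C)C(C)(C)C)CC[C@](C)(O[Si](C)(C)C(C)(C)C)C1=CO[Si](C)(C)C
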